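## Structural features

- The target is a C30 triterpenoid made of two bicyclic halves. One is a trans-fused octahydro-1-benzoxepine (an oxepane fused to a cyclohexane). The other is a cis-fused perhydroazulene (a cyclopentane fused to a cycloheptane). A two-carbon chain joins C6′ of the first to C5 of the second.
- There are eleven stereocentres. The benzoxepine half holds the remote carbinol C3′ next to the gem-dimethyl ether carbon C2′ and the contiguous set C9a′–C5a′–C6′–C7′. The azulene half holds C1–C8a–C3a on the five-membered ring and C5–C6–C7 on the seven-membered ring.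
- Both ends of the bridge sit on methine carbons flanked by a quaternary carbon (C5a′, C4) and a fully substituted oxygenated carbon (C7′, C6). Any bond made there is neopentyl in character.
- The fragile groups are the trisubstituted C6–C7 oxirane (acid, neighbouring hydroxyls), the tertiary alcohols at C1 and C7′ (the latter axial and syn to the angular methyl) and the tertiary ether O1′–C2′.
- The real difficulty is the cis-fused seven-membered ring: it carries the quaternary C4 beside the ring fusion, and C5 and the epoxide lie far from any controlling element. The tertiary ether inside a seven-membered ring is the second hard point.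
- The key step uses the cyclopentane C1–C2–C3–C3a–C8a. C8a bears C8 and C3a bears C4 with its two methyl groups. The C8a–C3a bond can therefore join an alkyne carbon (propargylic to the C1 methyl carbinol) to the inner carbon of a prenyl group, whose C(CH3)2 end reappears as an isopropenyl group, a latent C4.

## Logic of the disconnections

38 from 37: only two O–Si bonds are cut. The oxirane tolerates fluoride but not acid, so both silyl ethers are kept to the last step. The demand is a neutral or basic deprotection.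

37 from 36 from 35: the two C–O bonds of the oxirane are cut back to the C6=C7 alkene. The alkene is robust through the fragment union, and a bromohydrin puts oxygen on the face opposite to the one an electrophile attacks. The demand is bromonium formation on the lower face and anti opening.

35 from 34 from 33: the C6–CH3 bond is cut to a C6 ketone. That ketone is what makes the union possible. The demand is enolisation toward C7 (CH2), not toward the hindered C5.

33 from 32 and 16: the central CH2–CH2 bond of the bridge is cut. Each half then ends in a one-carbon unit, and a radical addition to an exocyclic enone is indifferent to the neopentyl surroundings. The gain is two C15 halves of equal size. The demand is hydrogen delivery to C5 from the lower face.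

32 from 31 from 30 from 29: the C–I bond, then C6′–H with CH2–O, then C7′–CH3 are cut back to an exocyclic enone. Two additions to one enone set C7′ and C6′. Both demand attack anti to the axial C5a′ methyl group.

29 from 28 from 27 from 26: the O1′–C2′ bond is cut to a hydroxy epoxide and then to a trisubstituted alkene. C3′ comes from a reagent-controlled epoxidation. The demand is opening at the tertiary epoxide carbon (seven-membered ring), not at C3′.

26 from 25 from 20 and 21: the C5a′–C5′ bond and the C6′=CH2 bond are cut. One conjugate addition with enolate trapping builds the quaternary centre trans to oxygen and fixes the enone regiochemistry. 20 goes back through 19 and 18 to 17 (C7′=O by allylic oxidation, C9a′ by ketone reduction).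

16 from 13 from 12 from 10: the second C4–CH3 bond and C5=CH2, then C4=C5 (metathesis), then C6–C7 (acylation) are cut. The isopropenyl group becomes the gem-dimethyl carbon without any C–H functionalisation. The demand is metathesis of a 1,1-disubstituted alkene with a vinyl ketone. 10 comes from 9 and 8 by functional group changes.

8 from 7 from 6: C8a–H and then the C8a–C3a bond are cut (key step). A carbocycle with three stereocentres falls back to an acyclic enyne with one. The demands are insertion on the correct alkene face and hydride delivery anti to the isopropenyl group.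

6 from 5, 4, 3, 2 and 1: the bond to the ester carbon, the alkyne (from an epoxy chloride) and the C1 stereocentre (asymmetric epoxidation of an allylic alcohol) are cut. The demand is that the C–O bond at the quaternary carbon is never broken.

## Other disconnections considered

The three alternatives build the benzoxepine half; their locants are primed here.

Alternative 1: The cut is the C3′=C4′ bond of the ether ring. Diene A1 would be closed by (H2IMes)(PCy3)Cl2Ru=CHPh (second-generation Grubbs catalyst) to dihydrooxepine A2.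
- In its favour: two quaternary carbons assist the ring closure, and there is no regiochemical choice. On that point it is the equal or the better of step 19.
- Against it: the tertiary 1,1-dimethylallyl ether must be made intermolecularly on a hindered carbinol. A1 needs oxygen trans to the allyl group, whereas desymmetrising reductions of 2,2-disubstituted cyclohexane-1,3-diones usually place hydroxyl cis to the larger group. A2 still lacks the C3′ hydroxyl, which must go on the more hindered alkene carbon with facial control far from the ring fusion. Its C6′ ketal must still become the one-carbon branch and the C7′ carbinol.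
- Comparison: it closes one ring and sets no stereocentre, where steps 16–19 set C5a′ and C3′. The mechanism is carbene metathesis, against an ionic epoxide opening. In steps it should be longer by about three for the hydroxyl and three for C6′/C7′.

Alternative 2: The cut is the C6′–C7′ bond together with an O–CH2 bond. Oxime A3 would be oxidised (NaOCl) to nitrile oxide A4, which adds to the vinyl group on C5a′ to give isoxazoline A5.
- In its favour: one step closes the cyclohexane and delivers C7′ as a masked ketone with an oxygenated CH2 on C6′ (N–O cleavage, for example with Mo(CO)6). This is exactly the pattern that steps 16, 21 and 22 assemble separately, so here it is the better.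
- Against it: a monocyclic oxepane with adjacent quaternary and tertiary centres and the tertiary ether must be built first, where a seven-membered ring gives weak stereocontrol relative to C3′. The vinyl group on a quaternary carbon is a hindered dipolarophile. C6′ depends on the facial course of the cycloaddition.
- Comparison: the mechanism is a concerted dipolar cycloaddition, against stepwise polar additions. Step economy is equal at best, because A3 should cost more steps than 26.

Alternative 3: The cuts are O1′–C2′ and C5a′–C6′. Bis-epoxide A6 would be treated with Me3SiOTf: the inner epoxide oxygen opens the terminal epoxide and the allylsilane closes the carbocycle, giving A7.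
- In its favour: both rings form in one step, and C3′, C5a′, C6′ and C9a′ derive from two reagent-controlled epoxidations and one alkene geometry. In step economy and economy of stereocontrol for this half it is clearly the better of steps 13–20. The anti opening should fix the trans fusion as reliably as the anti conjugate addition of step 16.
- Against it: such cascades are sensitive to exo opening and early termination. A triene must be epoxidised twice beside an allylsilane. The C7′ methylene of A7 must become a carbinol with axial hydroxyl, which epoxidation and hydride opening would not give, and the ketone path passes through a β-acyloxy ketone prone to elimination.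
- Comparison: the ether bond has the same polarity as in step 19, but it is formed together with the C–C bond. The chosen plan separates the two events so that each centre can be checked.

None of the three addresses the perhydroazulene, which is where the chosen key step puts its weight.

Key step: step 6

Remark on the chemistry: locants C1–C8a are those of the azulene half and primed locants those of the 1-benzoxepine half; "upper face" of the azulene half is the face of the C1 methyl group, the C8a–C8 bond and the C5 side chain, and "lower face" is that of the ring-fusion hydrogens and the C1 oxygen.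

Remark on the chemistry: the precursor and product of the key step agree with the target (precursor R; product Z, 2R,5S) and need no change. Only the way to the precursor is corrected: catalytic enantioselective addition of a propiolate to a dialkyl methyl ketone lacks reliable precedent and a tertiary alcohol resolves poorly, so the carbinol centre is taken from an asymmetric epoxidation of 1.

Remark on the chemistry (assumption): in the cis-fused azulene intermediates reagents are assumed to reach C5 and the C6=C7 alkene from the lower face; steps 24 and 27 rest on this and each has a fallback for the opposite case.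

## Steps

Step 1
Reactants: 1 geraniol
Product: 2 [(2R,3R)-3-methyl-3-(4-methylpent-3-en-1-yl)oxiran-2-yl]methanol
Conditions: Ti(Oi-Pr)4 (cat.), D-(−)-diisopropyl tartrate, t-BuOOH, 4 Å sieves, CH2Cl2, −20 °C
Reagents that add atoms: tert-butyl hydroperoxide, CC(C)(C)OO
Why: Sharpless asymmetric epoxidation; only the allylic alkene binds titanium, and the D-tartrate should deliver oxygen to the face that gives the (2R,3R)-epoxide, whose quaternary carbon becomes C1.

Step 2
Reactants: 2 [(2R,3R)-3-methyl-3-(4-methylpent-3-en-1-yl)oxiran-2-yl]methanol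
Product: 3 (2R,3S)-3-(chloromethyl)-2-methyl-2-(4-methylpent-3-en-1-yl)oxirane
Conditions: PPh3, CCl4, NaHCO3, reflux
Reagents that add atoms: carbon tetrachloride, ClC(Cl)(Cl)Cl
Why: Appel chlorination of a primary alcohol under neutral conditions, which should leave the acid-labile trisubstituted epoxide intact.

Step 3
Reactants: 3 (2R,3S)-3-(chloromethyl)-2-methyl-2-(4-methylpent-3-en-1-yl)oxirane
Product: 4 (3R)-3,7-dimethyloct-6-en-1-yn-3-ol
Conditions: n-BuLi (3.2 equiv), THF, −78 to −30 °C
Reagents that add atoms: none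
Why: Base-induced double elimination of a 2,3-epoxy chloride (deprotonation at CH2Cl, opening to the chlorovinyl alkoxide, loss of HCl); the C–O bond at the quaternary carbon is never broken, so the tertiary propargylic alcohol keeps the configuration set in step 1.

Step 4
Reactants: 4 (3R)-3,7-dimethyloct-6-en-1-yn-3-ol
Product: 5 {[(3R)-3,7-dimethyloct-6-en-1-yn-3-yl]oxy}triethylsilane
Conditions: Et3SiOTf, 2,6-lutidine, CH2Cl2, −78 to 0 °C
Reagents that add atoms: triethylsilyl trifluoromethanesulfonate, CC[Si](CC)(CC)OS(=O)(=O)C(F)(F)F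
Why: Silylation of a tertiary alcohol with a silyl triflate; the triethylsilyl ether is small at oxygen (so methyl stays the dominant group at C1 in step 6), blocks lactonisation of the later Z enoate and falls to fluoride in step 29.

Step 5
Reactants: 5 {[(3R)-3,7-dimethyloct-6-en-1-yn-3-yl]oxy}triethylsilane
Product: 6 methyl (4R)-4,8-dimethyl-4-[(triethylsilyl)oxy]non-7-en-2-ynoate
Conditions: n-BuLi, THF, −78 °C; ClCO2Me
Reagents that add atoms: methyl chloroformate, COC(=O)Cl
Why: C-acylation of a lithium acetylide with a chloroformate, a standard route to ynoates.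

Step 6
Reactants: 6 methyl (4R)-4,8-dimethyl-4-[(triethylsilyl)oxy]non-7-en-2-ynoate
Product: 7 methyl (2Z)-[(2R,5S)-2-methyl-5-(prop-1-en-2-yl)-2-[(triethylsilyl)oxy]cyclopentylidene]acetate
Conditions: Pd(OAc)2 (5 mol%), PPh3 (10 mol%), PhH, 70 °C
Reagents that add atoms: none
Why: Palladium-catalysed Alder-ene type cycloisomerization of a 1,6-enyne, a known reaction class that includes ynoates and prenyl-type alkenes. A divalent palladium hydride (or, with the same outcome, a palladacyclopentene of tetravalent palladium) adds to the alkyne so that palladium sits on C8a. The alkenylpalladium then inserts the trisubstituted alkene by 5-exo-trig carbopalladation, which forms the C8a–C3a bond and closes the cyclopentane. β-Hydride elimination from a methyl group of the tertiary alkylpalladium releases the isopropenyl group and the catalyst. Syn addition across the alkyne fixes the exocyclic enoate as the Z isomer, ester on the side of C1. The new centre C3a is controlled by the quaternary C1: the CMe2–Pd terminus and the C1 methyl group (larger at short range than a silyloxy group) should both lie pseudo-equatorial on the forming ring, which puts isopropenyl cis to methyl and trans to OSiEt3. The step also needs elimination toward methyl and not toward C3a–H (conjugated 1,3-diene); six methyl hydrogens against one ring hydrogen favour the 1,4-diene.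

Step 7
Reactants: 7 methyl (2Z)-[(2R,5S)-2-methyl-5-(prop-1-en-2-yl)-2-[(triethylsilyl)oxy]cyclopentylidene]acetate
Product: 8 methyl 2-[(1R,2R,5R)-2-methyl-5-(prop-1-en-2-yl)-2-[(triethylsilyl)oxy]cyclopentyl]acetate
Conditions: [(Ph3P)CuH]6 (5 mol%), 1,2-(Ph2P)2C6H4 (6 mol%), PhMe2SiH, t-BuOH, PhMe, rt
Reagents that add atoms: none
Why: Copper hydride conjugate reduction (1,4-hydride addition, then protonation of the silyl ketene acetal), selective for the enoate over the 1,1-disubstituted alkene. Hydride should reach C8a from the lower face, away from the isopropenyl group on C3a and the methyl group on C1, so C8a–H ends cis to C3a–H as the cis ring fusion needs.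

Step 8
Reactants: 8 methyl 2-[(1R,2R,5R)-2-methyl-5-(prop-1-en-2-yl)-2-[(triethylsilyl)oxy]cyclopentyl]acetate
Product: 9 2-[(1R,2R,5R)-2-methyl-5-(prop-1-en-2-yl)-2-[(triethylsilyl)oxy]cyclopentyl]ethan-1-ol
Conditions: LiAlH4, Et2O, 0 °C
Reagents that add atoms: none
Why: Hydride reduction of an ester to the primary alcohol; the tertiary silyl ether and the alkene are inert.

Step 9
Reactants: 9 2-[(1R,2R,5R)-2-methyl-5-(prop-1-en-2-yl)-2-[(triethylsilyl)oxy]cyclopentyl]ethan-1-ol
Product: 10 triethyl{[(1R,2R,3R)-2-(2-iodoethyl)-1-methyl-3-(prop-1-en-2-yl)cyclopentyl]oxy}silane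
Conditions: I2, PPh3, imidazole, CH2Cl2, 0 °C to rt
Reagents that add atoms: iodine, II
Why: Appel-type iodination of a primary alcohol via the alkoxyphosphonium salt under buffered conditions.

Step 10
Reactants: 10 triethyl{[(1R,2R,3R)-2-(2-iodoethyl)-1-methyl-3-(prop-1-en-2-yl)cyclopentyl]oxy}silane
Product: 12 5-[(1R,2R,5R)-2-methyl-5-(prop-1-en-2-yl)-2-[(triethylsilyl)oxy]cyclopentyl]pent-1-en-3-one, via alkylzinc iodide 11 (not isolated)
Conditions: Zn, LiCl, THF, 40 °C; then Pd(PPh3)4 (5 mol%), CH2=CHCOCl, 0 °C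
Reagents that add atoms: acryloyl chloride, C=CC(=O)Cl
Why: Zinc insertion into a primary iodide followed by Negishi acylation with an acid chloride; the mild organozinc tolerates the silyl ether, and low temperature with excess acid chloride should limit addition to the new vinyl ketone.

Step 11
Reactants: 12 5-[(1R,2R,5R)-2-methyl-5-(prop-1-en-2-yl)-2-[(triethylsilyl)oxy]cyclopentyl]pent-1-en-3-one
Product: 13 (1R,3aR,8aR)-1,4-dimethyl-1-[(triethylsilyl)oxy]-2,3,3a,7,8,8a-hexahydroazulen-6(1H)-one
Conditions: (H2IMes)Cl2Ru=CH(2-i-PrOC6H4) (second-generation Hoveyda–Grubbs catalyst, 5 mol%), PhMe (5 mM), 80 °C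
Reagents that add atoms: none
Why: Ring-closing metathesis of a vinyl ketone with a 1,1-disubstituted alkene to a β-methyl cycloheptenone; the cis arrangement of the two arms set in step 7 makes the closure possible and fixes the cis ring fusion.

Step 12
Reactants: 13 (1R,3aR,8aR)-1,4-dimethyl-1-[(triethylsilyl)oxy]-2,3,3a,7,8,8a-hexahydroazulen-6(1H)-one
Product: 16 (1R,3aR,8aR)-1,4,4-trimethyl-5-methylidene-1-[(triethylsilyl)oxy]octahydroazulen-6(1H)-one, via silyl enol ether 14 (not isolated), via Mannich base 15 (not isolated)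
Conditions: Me2CuLi (from MeLi, CuI), Me3SiCl, Et2O/THF, −78 to −20 °C; CH2=NMe2+ I−, CH2Cl2, rt; MeI; NaHCO3
Reagents that add atoms: lithium dimethylcuprate, [Li+].C[Cu-]C; N,N-dimethylmethyleneiminium iodide, C=[N+](C)C.[I-]
Why: Cuprate conjugate addition with silyl trapping, Mannich reaction of the silyl enol ether and Hofmann-type elimination (α-methylenation). Methyl addition makes C4 the gem-dimethyl carbon (no stereocentre), and the enolate regiochemistry puts the methylene group on C5 only.

Step 13
Reactants: 17 2-methylcyclohex-2-en-1-one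
Product: 18 (1R)-2-methylcyclohex-2-en-1-ol
Conditions: (S)-Me-CBS oxazaborolidine (10 mol%), BH3·SMe2, THF, −20 °C
Reagents that add atoms: none
Why: Corey–Bakshi–Shibata reduction; the alkenyl arm acts as the large group, so the (S)-catalyst should give the (R)-allylic alcohol, whose carbinol carbon becomes C9a′.

Step 14
Reactants: 18 (1R)-2-methylcyclohex-2-en-1-ol
Product: 19 tert-butyl(dimethyl){[(1R)-2-methylcyclohex-2-en-1-yl]oxy}silane
Conditions: t-BuMe2SiCl, imidazole, DMF, rt
Reagents that add atoms: tert-butyldimethylsilyl chloride, CC(C)(C)[Si](C)(C)Cl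
Why: Standard silylation; the bulky silyl ether is the directing group for step 16.

Step 15
Reactants: 19 tert-butyl(dimethyl){[(1R)-2-methylcyclohex-2-en-1-yl]oxy}silane
Product: 20 (4R)-4-[(tert-butyldimethylsilyl)oxy]-3-methylcyclohex-2-en-1-one
Conditions: Rh2(cap)4 (cap = caprolactamate, 1 mol%), t-BuOOH, K2CO3, CH2Cl2, rt
Reagents that add atoms: tert-butyl hydroperoxide, CC(C)(C)OO
Why: Allylic C–H oxidation of a cyclohexene to the enone; the ring CH2 at the unsubstituted alkene end is the reactive site, and the C–O stereocentre is not touched.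

Step 16
Reactants: 20 (4R)-4-[(tert-butyldimethylsilyl)oxy]-3-methylcyclohex-2-en-1-one; 21 5-bromo-2-methylpent-2-ene
Product: 25 (3R,4R)-4-[(tert-butyldimethylsilyl)oxy]-3-methyl-2-methylidene-3-(4-methylpent-3-en-1-yl)cyclohexan-1-one, via homoprenylmagnesium bromide 22 (not isolated), via silyl enol ether 23 (not isolated), via Mannich base 24 (not isolated)
Conditions: Mg, THF; CuBr·SMe2 (20 mol%), Me3SiCl, THF, −78 °C; CH2=NMe2+ I−, CH2Cl2, rt; MeI; NaHCO3
Reagents that add atoms: N,N-dimethylmethyleneiminium iodide, C=[N+](C)C.[I-]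
Why: Copper-catalysed conjugate addition of a Grignard reagent with silyl trapping, then Mannich reaction and elimination (α-methylenation). The nucleophile should add to C5a′ anti to the neighbouring silyloxy group, which sets the quaternary centre with the chain trans to oxygen (the future trans ring fusion), and the enolate places the methylene group on C6′ only.

Step 17
Reactants: 25 (3R,4R)-4-[(tert-butyldimethylsilyl)oxy]-3-methyl-2-methylidene-3-(4-methylpent-3-en-1-yl)cyclohexan-1-one
Product: 26 (3R,4R)-4-hydroxy-3-methyl-2-methylidene-3-(4-methylpent-3-en-1-yl)cyclohexan-1-one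
Conditions: HF·pyridine, THF, 0 °C to rt
Reagents that add atoms: none
Why: Acidic fluoride cleavage of a silyl ether; it is done before epoxidation because HF would open an epoxide, and basic fluoride is avoided beside the exocyclic enone.

Step 18
Reactants: 26 (3R,4R)-4-hydroxy-3-methyl-2-methylidene-3-(4-methylpent-3-en-1-yl)cyclohexan-1-one
Product: 27 (3R,4R)-3-{2-[(2R)-3,3-dimethyloxiran-2-yl]ethyl}-4-hydroxy-3-methyl-2-methylidenecyclohexan-1-one
Conditions: D-fructose-derived Shi ketone (30 mol%), KHSO5 (as 2KHSO5·KHSO4·K2SO4), K2CO3, Bu4NHSO4, MeCN/CH2(OMe)2/aq. Na2B4O7, 0 °C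
Reagents that add atoms: potassium peroxymonosulfate, [K+].[O-]S(=O)(=O)OO
Why: Shi asymmetric epoxidation; the chiral dioxirane should give the (R)-epoxide of the trisubstituted alkene (future C3′), and the electron-poor, hindered exocyclic enone should not compete for the electrophilic oxidant.

Step 19
Reactants: 27 (3R,4R)-3-{2-[(2R)-3,3-dimethyloxiran-2-yl]ethyl}-4-hydroxy-3-methyl-2-methylidenecyclohexan-1-one
Product: 28 (3R,5aR,9aR)-3-hydroxy-2,2,5a-trimethyl-6-methylideneoctahydro-1-benzoxepin-7(2H)-one
Conditions: camphorsulfonic acid (20 mol%), CH2Cl2, 0 °C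
Reagents that add atoms: none
Why: Acid-catalysed intramolecular epoxide opening by the equatorial hydroxyl at the tertiary carbon C2′ (endo mode, seven-membered ring), favoured by the cationic character of the fully substituted epoxide carbon. The C3′–O bond is untouched, so C3′ stays R, and the trans fusion follows from step 16.

Step 20
Reactants: 28 (3R,5aR,9aR)-3-hydroxy-2,2,5a-trimethyl-6-methylideneoctahydro-1-benzoxepin-7(2H)-one
Product: 29 (3R,5aR,9aR)-3-[(tert-butyldimethylsilyl)oxy]-2,2,5a-trimethyl-6-methylideneoctahydro-1-benzoxepin-7(2H)-one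
Conditions: t-BuMe2SiOTf, 2,6-lutidine, CH2Cl2, −78 °C
Reagents that add atoms: tert-butyldimethylsilyl trifluoromethanesulfonate, CC(C)(C)[Si](C)(C)OS(=O)(=O)C(F)(F)F
Why: Silylation of a hindered secondary alcohol with a silyl triflate at low temperature, which should spare the enone.

Step 21
Reactants: 29 (3R,5aR,9aR)-3-[(tert-butyldimethylsilyl)oxy]-2,2,5a-trimethyl-6-methylideneoctahydro-1-benzoxepin-7(2H)-one
Product: 30 tert-butyl(dimethyl){[(3R,5aR,7S,9aR)-2,2,5a,7-tetramethyl-6-methylidene-7-[(trimethylsilyl)oxy]decahydro-1-benzoxepin-3-yl]oxy}silane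
Conditions: MeLi, CeCl3, THF, −78 °C; then Me3SiCl, Et3N, −78 to 0 °C
Reagents that add atoms: methyllithium, [Li]C; chlorotrimethylsilane, C[Si](C)(C)Cl
Why: 1,2-Addition of an organocerium reagent to an enone; axial attack at C7′ is blocked by the syn-axial C5a′ methyl group, so methyl should enter equatorially and leave the oxygen axial (7S). Silylating the alkoxide in the same flask prevents borane delivery from this oxygen in step 22.

Step 22
Reactants: 30 tert-butyl(dimethyl){[(3R,5aR,7S,9aR)-2,2,5a,7-tetramethyl-6-methylidene-7-[(trimethylsilyl)oxy]decahydro-1-benzoxepin-3-yl]oxy}silane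
Product: 31 (3R,5aR,6S,7S,9aR)-3-[(tert-butyldimethylsilyl)oxy]-6-(hydroxymethyl)-2,2,5a,7-tetramethyldecahydro-1-benzoxepin-7-ol
Conditions: BH3·THF, THF, 0 °C to rt; NaOH, H2O2, EtOH, 50 °C
Reagents that add atoms: hydrogen peroxide, OO
Why: Hydroboration–oxidation of a 1,1-disubstituted alkene. Borane should approach C6′ from the face opposite the axial C5a′ methyl and the axial C7′ oxygen, so hydrogen becomes axial and the CH2OH group equatorial. The alkaline oxidative work-up also cleaves the tertiary trimethylsilyl ether.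

Step 23
Reactants: 31 (3R,5aR,6S,7S,9aR)-3-[(tert-butyldimethylsilyl)oxy]-6-(hydroxymethyl)-2,2,5a,7-tetramethyldecahydro-1-benzoxepin-7-ol
Product: 32 (3R,5aR,6R,7S,9aR)-3-[(tert-butyldimethylsilyl)oxy]-6-(iodomethyl)-2,2,5a,7-tetramethyldecahydro-1-benzoxepin-7-ol
Conditions: I2, PPh3, imidazole, THF, 0 °C to rt
Reagents that add atoms: iodine, II
Why: Appel-type iodination, selective for the primary hydroxyl; the tertiary alcohol does not form a reactive alkoxyphosphonium salt.

Step 24
Reactants: 32 (3R,5aR,6R,7S,9aR)-3-[(tert-butyldimethylsilyl)oxy]-6-(iodomethyl)-2,2,5a,7-tetramethyldecahydro-1-benzoxepin-7-ol; 16 (1R,3aR,8aR)-1,4,4-trimethyl-5-methylidene-1-[(triethylsilyl)oxy]octahydroazulen-6(1H)-one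
Product: 33 (1R,3aR,5R,8aR)-5-{2-[(3R,5aR,6R,7S,9aR)-3-[(tert-butyldimethylsilyl)oxy]-7-hydroxy-2,2,5a,7-tetramethyldecahydro-1-benzoxepin-6-yl]ethyl}-1,4,4-trimethyl-1-[(triethylsilyl)oxy]octahydroazulen-6(1H)-one
Conditions: (Me3Si)3SiH (slow addition), AIBN, PhMe, 80 °C
Reagents that add atoms: none
Why: Giese radical conjugate addition; the primary radical from 32 adds to the unhindered methylene terminus of 16 and so forms the bridge despite the neopentyl surroundings. The resulting α-keto radical at C5 should take hydrogen from the bulky silane on the lower face, which puts the side chain on the upper face (5R).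

Step 25
Reactants: 33 (the C6 ketone from step 24)
Product: 34 (1R,3aR,5R,8aR)-5-{2-[(3R,5aR,6R,7S,9aR)-3-[(tert-butyldimethylsilyl)oxy]-7-hydroxy-2,2,5a,7-tetramethyldecahydro-1-benzoxepin-6-yl]ethyl}-1,4,4-trimethyl-1-[(triethylsilyl)oxy]-1,2,3,3a,4,5,8,8a-octahydroazulen-6-yl trifluoromethanesulfonate
Conditions: KN(SiMe3)2 (2.2 equiv), PhNTf2, THF, −78 °C
Reagents that add atoms: N-phenylbis(trifluoromethanesulfonimide), O=S(=O)(N(c1ccccc1)S(=O)(=O)C(F)(F)F)C(F)(F)F
Why: Kinetic enolate formation and O-triflation; deprotonation should occur at the C7 methylene and not at the hindered C5 methine, so C5 is not epimerised, and the extra base only covers the free tertiary hydroxyl.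

Step 26
Reactants: 34 (the enol triflate from step 25)
Product: 35 (3R,5aR,6R,7S,9aR)-3-[(tert-butyldimethylsilyl)oxy]-2,2,5a,7-tetramethyl-6-{2-[(1R,3aR,5S,8aR)-1,4,4,6-tetramethyl-1-[(triethylsilyl)oxy]-1,2,3,3a,4,5,8,8a-octahydroazulen-5-yl]ethyl}decahydro-1-benzoxepin-7-ol
Conditions: Fe(acac)3 (10 mol%), MeMgBr (3.5 equiv), THF/NMP, −30 to 0 °C
Reagents that add atoms: methylmagnesium bromide, C[Mg]Br
Why: Iron-catalysed cross-coupling of an alkenyl triflate with a methyl Grignard reagent, which installs the C6 methyl group with the alkene fixed at C6=C7; the C5 descriptor changes to S by priority only.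

Step 27
Reactants: 35 (the C6=C7 alkene from step 26)
Product: 36 bromohydrin of 35: (5R,6R,7R)-7-bromo-6-hydroxy at the azulene half, all other centres as in 35
Conditions: N-bromosuccinimide, CaCO3, MeOCH2CH2OMe/H2O, 0 °C
Reagents that add atoms: N-bromosuccinimide, O=C1CCC(=O)N1Br; water, O
Why: Bromohydrin formation by anti addition; the bromonium ion should form on the lower face, away from the C5 side chain, and water then enters on the upper face at the tertiary C6. The regioisomeric bromohydrin would give the same oxirane in step 28.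

Step 28
Reactants: 36 (the bromohydrin from step 27)
Product: 37 1-O-triethylsilyl-3′-O-tert-butyldimethylsilyl ether of 38
Conditions: K2CO3, MeOH, rt
Reagents that add atoms: none
Why: Intramolecular Williamson closure; the upper-face alkoxide displaces the lower-face bromide with inversion at C7, which gives the oxirane on the upper face (6R,7S).

Step 29
Reactants: 37 1-O-triethylsilyl-3′-O-tert-butyldimethylsilyl ether of 38
Product: 38 (3R,5aR,6R,7S,9aR)-6-{2-[(1R,3aR,5R,6R,7S,8aR)-6,7-epoxy-1-hydroxy-1,4,4,6-tetramethyldecahydroazulen-5-yl]ethyl}-2,2,5a,7-tetramethyldecahydro-1-benzoxepine-3,7-diol (CNP0216138.1)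
Conditions: Bu4NF, THF, rt to 50 °C
Reagents that add atoms: none
Why: Fluoride cleavage of both silyl ethers under non-acidic conditions that the oxirane tolerates; attack of the freed C1 alkoxide on the oxirane would need a trans-fused bicyclic ether and should not compete.

## Compound list

1 | geraniol, (2E)-3,7-dimethylocta-2,6-dien-1-ol | CC(C)=CCC/C(C)=C/CO | starting material
2 | [(2R,3R)-3-methyl-3-(4-methylpent-3-en-1-yl)oxiran-2-yl]methanol | OC[C@H]1O[C@]1(C)CCC=C(C)C | intermediate
3 | (2R,3S)-3-(chloromethyl)-2-methyl-2-(4-methylpent-3-en-1-yl)oxirane | ClC[C@H]1O[C@]1(C)CCC=C(C)C | intermediate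
4 | (3R)-3,7-dimethyloct-6-en-1-yn-3-ol | C#C[C@](C)(O)CCC=C(C)C | intermediate
5 | {[(3R)-3,7-dimethyloct-6-en-1-yn-3-yl]oxy}triethylsilane | C#C[C@](C)(O[Si](CC)(CC)CC)CCC=C(C)C | intermediate
6 | methyl (4R)-4,8-dimethyl-4-[(triethylsilyl)oxy]non-7-en-2-ynoate | COC(=O)C#C[C@](C)(O[Si](CC)(CC)CC)CCC=C(C)C | intermediate
7 | methyl (2Z)-[(2R,5S)-2-methyl-5-(prop-1-en-2-yl)-2-[(triethylsilyl)oxy]cyclopentylidene]acetate | COC(=O)/C=C1/[C@H](C(C)=C)CC[C@@]1(C)O[Si](CC)(CC)CC | intermediate
8 | methyl 2-[(1R,2R,5R)-2-methyl-5-(prop-1-en-2-yl)-2-[(triethylsilyl)oxy]cyclopentyl]acetate | CC(=C)[C@@H]1CC[C@@](C)(O[Si](CC)(CC)CC)[C@@H]1CC(=O)OC | intermediate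
9 | 2-[(1R,2R,5R)-2-methyl-5-(prop-1-en-2-yl)-2-[(triethylsilyl)oxy]cyclopentyl]ethan-1-ol | CC(=C)[C@@H]1CC[C@@](C)(O[Si](CC)(CC)CC)[C@@H]1CCO | intermediate
10 | triethyl{[(1R,2R,3R)-2-(2-iodoethyl)-1-methyl-3-(prop-1-en-2-yl)cyclopentyl]oxy}silane | CC(=C)[C@@H]1CC[C@@](C)(O[Si](CC)(CC)CC)[C@@H]1CCI | intermediate
11 | {2-[(1R,2R,5R)-2-methyl-5-(prop-1-en-2-yl)-2-[(triethylsilyl)oxy]cyclopentyl]ethyl}zinc iodide | CC(=C)[C@@H]1CC[C@@](C)(O[Si](CC)(CC)CC)[C@@H]1CC[Zn]I | intermediate
12 | 5-[(1R,2R,5R)-2-methyl-5-(prop-1-en-2-yl)-2-[(triethylsilyl)oxy]cyclopentyl]pent-1-en-3-one | CC(=C)[C@@H]1CC[C@@](C)(O[Si](CC)(CC)CC)[C@@H]1CCC(=O)C=C | intermediate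
13 | (1R,3aR,8aR)-1,4-dimethyl-1-[(triethylsilyl)oxy]-2,3,3a,7,8,8a-hexahydroazulen-6(1H)-one | O=C1C=C(C)[C@@H]2CC[C@@](C)(O[Si](CC)(CC)CC)[C@@H]2CC1 | intermediate
14 | triethyl{[(1R,3aR,8aR)-1,4,4-trimethyl-6-[(trimethylsilyl)oxy]-1,2,3,3a,4,7,8,8a-octahydroazulen-1-yl]oxy}silane | C[Si](C)(C)OC1=CC(C)(C)[C@@H]2CC[C@@](C)(O[Si](CC)(CC)CC)[C@@H]2CC1 | intermediate
15 | (1R,3aR,8aR)-5-[(dimethylamino)methyl]-1,4,4-trimethyl-1-[(triethylsilyl)oxy]octahydroazulen-6(1H)-one (C5 epimers) | O=C1C(CN(C)C)C(C)(C)[C@@H]2CC[C@@](C)(O[Si](CC)(CC)CC)[C@@H]2CC1 | intermediate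
16 | (1R,3aR,8aR)-1,4,4-trimethyl-5-methylidene-1-[(triethylsilyl)oxy]octahydroazulen-6(1H)-one | O=C1C(=C)C(C)(C)[C@@H]2CC[C@@](C)(O[Si](CC)(CC)CC)[C@@H]2CC1 | intermediate
17 | 2-methylcyclohex-2-en-1-one | CC1=CCCCC1=O | starting material
18 | (1R)-2-methylcyclohex-2-en-1-ol | O[C@@H]1CCCC=C1C | intermediate
19 | tert-butyl(dimethyl){[(1R)-2-methylcyclohex-2-en-1-yl]oxy}silane | CC(C)(C)[Si](C)(C)O[C@@H]1CCCC=C1C | intermediate
20 | (4R)-4-[(tert-butyldimethylsilyl)oxy]-3-methylcyclohex-2-en-1-one | CC(C)(C)[Si](C)(C)O[C@@H]1CCC(=O)C=C1C | intermediate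
21 | 5-bromo-2-methylpent-2-ene | CC(C)=CCCBr | starting material
22 | (4-methylpent-3-en-1-yl)magnesium bromide | CC(C)=CCC[Mg]Br | intermediate
23 | tert-butyl(dimethyl){[(1R,2R)-2-methyl-2-(4-methylpent-3-en-1-yl)-4-[(trimethylsilyl)oxy]cyclohex-3-en-1-yl]oxy}silane | CC(C)(C)[Si](C)(C)O[C@@H]1CCC(O[Si](C)(C)C)=C[C@@]1(C)CCC=C(C)C | intermediate
24 | (3R,4R)-4-[(tert-butyldimethylsilyl)oxy]-2-[(dimethylamino)methyl]-3-methyl-3-(4-methylpent-3-en-1-yl)cyclohexan-1-one (C2 epimers) | CC(C)(C)[Si](C)(C)O[C@@H]1CCC(=O)C(CN(C)C)[C@@]1(C)CCC=C(C)C | intermediate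
25 | (3R,4R)-4-[(tert-butyldimethylsilyl)oxy]-3-methyl-2-methylidene-3-(4-methylpent-3-en-1-yl)cyclohexan-1-one | CC(C)(C)[Si](C)(C)O[C@@H]1CCC(=O)C(=C)[C@@]1(C)CCC=C(C)C | intermediate
26 | (3R,4R)-4-hydroxy-3-methyl-2-methylidene-3-(4-methylpent-3-en-1-yl)cyclohexan-1-one | O[C@@H]1CCC(=O)C(=C)[C@@]1(C)CCC=C(C)C | intermediate
27 | (3R,4R)-3-{2-[(2R)-3,3-dimethyloxiran-2-yl]ethyl}-4-hydroxy-3-methyl-2-methylidenecyclohexan-1-one | O[C@@H]1CCC(=O)C(=C)[C@@]1(C)CC[C@H]1OC1(C)C | intermediate
28 | (3R,5aR,9aR)-3-hydroxy-2,2,5a-trimethyl-6-methylideneoctahydro-1-benzoxepin-7(2H)-one | CC1(C)O[C@@H]2CCC(=O)C(=C)[C@@]2(C)CC[C@H]1O | intermediate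
29 | (3R,5aR,9aR)-3-[(tert-butyldimethylsilyl)oxy]-2,2,5a-trimethyl-6-methylideneoctahydro-1-benzoxepin-7(2H)-one | CC1(C)O[C@@H]2CCC(=O)C(=C)[C@@]2(C)CC[C@H]1O[Si](C)(C)C(C)(C)C | intermediate
30 | tert-butyl(dimethyl){[(3R,5aR,7S,9aR)-2,2,5a,7-tetramethyl-6-methylidene-7-[(trimethylsilyl)oxy]decahydro-1-benzoxepin-3-yl]oxy}silane | CC1(C)O[C@@H]2CC[C@](C)(O[Si](C)(C)C)C(=C)[C@@]2(C)CC[C@H]1O[Si](C)(C)C(C)(C)C | intermediate
31 | (3R,5aR,6S,7S,9aR)-3-[(tert-butyldimethylsilyl)oxy]-6-(hydroxymethyl)-2,2,5a,7-tetramethyldecahydro-1-benzoxepin-7-ol | CC1(C)O[C@@H]2CC[C@](C)(O)[C@H](CO)[C@@]2(C)CC[C@H]1O[Si](C)(C)C(C)(C)C | intermediate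
32 | (3R,5aR,6R,7S,9aR)-3-[(tert-butyldimethylsilyl)oxy]-6-(iodomethyl)-2,2,5a,7-tetramethyldecahydro-1-benzoxepin-7-ol | CC1(C)O[C@@H]2CC[C@](C)(O)[C@H](CI)[C@@]2(C)CC[C@H]1O[Si](C)(C)C(C)(C)C | intermediate
33 | (1R,3aR,5R,8aR)-5-{2-[(3R,5aR,6R,7S,9aR)-3-[(tert-butyldimethylsilyl)oxy]-7-hydroxy-2,2,5a,7-tetramethyldecahydro-1-benzoxepin-6-yl]ethyl}-1,4,4-trimethyl-1-[(triethylsilyl)oxy]octahydroazulen-6(1H)-one | CC1(C)O[C@@H]2CC[C@](C)(O)[C@H](CC[C@@H]3C(C)(C)[C@@H]4CC[C@@](C)(O[Si](CC)(CC)CC)[C@@H]4CCC3=O)[C@@]2(C)CC[C@H]1O[Si](C)(C)C(C)(C)C | intermediate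
34 | enol triflate of 33: (1R,3aR,5R,8aR)-5-substituted 1,4,4-trimethyl-1-[(triethylsilyl)oxy]-1,2,3,3a,4,5,8,8a-octahydroazulen-6-yl trifluoromethanesulfonate, benzoxepine part as in 33 | CC1(C)O[C@@H]2CC[C@](C)(O)[C@H](CC[C@@H]3C(C)(C)[C@@H]4CC[C@@](C)(O[Si](CC)(CC)CC)[C@@H]4CC=C3OS(=O)(=O)C(F)(F)F)[C@@]2(C)CC[C@H]1O[Si](C)(C)C(C)(C)C | intermediate
35 | (3R,5aR,6R,7S,9aR)-3-[(tert-butyldimethylsilyl)oxy]-2,2,5a,7-tetramethyl-6-{2-[(1R,3aR,5S,8aR)-1,4,4,6-tetramethyl-1-[(triethylsilyl)oxy]-1,2,3,3a,4,5,8,8a-octahydroazulen-5-yl]ethyl}decahydro-1-benzoxepin-7-ol | CC1(C)O[C@@H]2CC[C@](C)(O)[C@H](CC[C@@H]3C(C)(C)[C@@H]4CC[C@@](C)(O[Si](CC)(CC)CC)[C@@H]4CC=C3C)[C@@]2(C)CC[C@H]1O[Si](C)(C)C(C)(C)C | intermediate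
36 | bromohydrin of 35: (1R,3aR,5R,6R,7R,8aR)-7-bromo-6-hydroxy-1,4,4,6-tetramethyl-1-[(triethylsilyl)oxy]decahydroazulen-5-yl unit, benzoxepine part as in 35 | CC1(C)O[C@@H]2CC[C@](C)(O)[C@H](CC[C@@H]3C(C)(C)[C@@H]4CC[C@@](C)(O[Si](CC)(CC)CC)[C@@H]4C[C@@H](Br)[C@]3(C)O)[C@@]2(C)CC[C@H]1O[Si](C)(C)C(C)(C)C | intermediate
37 | 1-O-triethylsilyl-3′-O-tert-butyldimethylsilyl ether of 38 (all stereocentres as in 38) | CC1(C)O[C@@H]2CC[C@](C)(O)[C@H](CC[C@@H]3C(C)(C)[C@@H]4CC[C@@](C)(O[Si](CC)(CC)CC)[C@@H]4C[C@@H]4O[C@@]43C)[C@@]2(C)CC[C@H]1O[Si](C)(C)C(C)(C)C | intermediate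
38 | CNP0216138.1, (3R,5aR,6R,7S,9aR)-6-{2-[(1R,3aR,5R,6R,7S,8aR)-6,7-epoxy-1-hydroxy-1,4,4,6-tetramethyldecahydroazulen-5-yl]ethyl}-2,2,5a,7-tetramethyldecahydro-1-benzoxepine-3,7-diol | CC1(C)O[C@@H]2CC[C@](C)(O)[C@H](CC[C@@H]3C(C)(C)[C@@H]4CC[C@@](C)(O)[C@@H]4C[C@@H]4O[C@@]43C)[C@@]2(C)CC[C@H]1O | target

## Step count and least certain steps

Total: 29 steps. Longest linear sequence: 18 steps (steps 1–12, then 24–29). The benzoxepine branch (steps 13–23) is 11 steps and joins at step 24.

Step 6 (key step). The alkene insertion may discriminate poorly between the two faces at C3a, since the only bias is methyl against silyloxy at C1. β-Hydride elimination may also turn toward the ring and give the conjugated diene, or the hindered ynoate may enter the cycle slowly.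
- Fallback: it sets out from 6 and closes the same bond by oxidative addition instead of hydropalladation.
- Hydroiodination (LiI, AcOH, MeCN) should give methyl (2Z)-3-iodo-4,8-dimethyl-4-[(triethylsilyl)oxy]nona-2,7-dienoate F1.
- An intramolecular Heck reaction (Pd(OAc)2, PPh3, Ag2CO3, MeCN, 80 °C) then proceeds by 5-exo carbopalladation and elimination toward methyl. It should give methyl (2E)-[(2R,5S)-2-methyl-5-(prop-1-en-2-yl)-2-[(triethylsilyl)oxy]cyclopentylidene]acetate F2.
- The alkene geometry is erased by the conjugate reduction of step 7, so the route is rejoined at 8. The cationic Heck manifold also admits chiral bisphosphines for catalyst control of the C3a face.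

Step 10. The organozinc may add to the vinyl ketone as it forms, or the enone may oligomerise.
- Fallback: it sets out from 10. Iodine–lithium exchange (t-BuLi, −78 °C) and addition to acrolein should give 5-[(1R,2R,5R)-2-methyl-5-(prop-1-en-2-yl)-2-[(triethylsilyl)oxy]cyclopentyl]pent-1-en-3-ol F3.
- Ring-closing metathesis of this allylic alcohol should give (1R,3aR,8aR)-1,4-dimethyl-1-[(triethylsilyl)oxy]-1,2,3,3a,6,7,8,8a-octahydroazulen-6-ol F4.
- Oxidation with MnO2 returns to 13.

Step 19. The hydroxyl may open the epoxide at C3′ (six-membered ring) in competition with the wanted attack at C2′, or the activated epoxide may rearrange to a ketone.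
- Fallback: it sets out from 27. Isomerisation of the epoxide (Me3SiOTf, 2,6-lutidine, then DBU; K2CO3, MeOH) should give (3R,4R)-4-hydroxy-3-[(3R)-3-hydroxy-4-methylpent-4-en-1-yl]-3-methyl-2-methylidenecyclohexan-1-one F5.
- Alkoxymercuration with Hg(OCOCF3)2 and NaCl work-up can close a ring only in the Markovnikov sense. It should give {[(3R,5aR,9aR)-3-hydroxy-2,5a-dimethyl-6-methylidene-7-oxodecahydro-1-benzoxepin-2-yl]methyl}mercury chloride F6.
- Bu3SnH with AIBN removes mercury and returns to 28.

Step 24. Hydrogen may be delivered to the C5 radical from the upper face, because the seven-membered ring is flexible and the bias rests only on the ring fusion and the C4 methyl groups. The primary radical may also be reduced before it adds.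
- Fallback: carbon instead of hydrogen enters from the accessible face, which gives the complementary configuration at C5. It sets out from 13.
- Me2CuLi, then BrCH2CO2Me, should give methyl 2-[(1R,3aR,5R,8aR)-1,4,4-trimethyl-6-oxo-1-[(triethylsilyl)oxy]decahydroazulen-5-yl]acetate F7.
- KN(SiMe3)2 and PhNTf2 should give methyl 2-[(1R,3aR,5R,8aR)-1,4,4-trimethyl-1-[(triethylsilyl)oxy]-6-{[(trifluoromethyl)sulfonyl]oxy}-1,2,3,3a,4,5,8,8a-octahydroazulen-5-yl]acetate F8.
- Fe(acac)3 and MeMgBr should give methyl 2-[(1R,3aR,5S,8aR)-1,4,4,6-tetramethyl-1-[(triethylsilyl)oxy]-1,2,3,3a,4,5,8,8a-octahydroazulen-5-yl]acetate F9.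
- LiOH should give 2-[(1R,3aR,5S,8aR)-1,4,4,6-tetramethyl-1-[(triethylsilyl)oxy]-1,2,3,3a,4,5,8,8a-octahydroazulen-5-yl]acetic acid F10.
- N-Hydroxyphthalimide and a carbodiimide should give 1,3-dioxoisoindolin-2-yl 2-[(1R,3aR,5S,8aR)-1,4,4,6-tetramethyl-1-[(triethylsilyl)oxy]-1,2,3,3a,4,5,8,8a-octahydroazulen-5-yl]acetate F11.
- Decarboxylative Giese addition to enone 29 ([Ru(bpy)3](PF6)2, Hantzsch ester, i-Pr2NEt, blue light), with axial protonation at C6′, should give (3R,5aR,6R,9aR)-3-[(tert-butyldimethylsilyl)oxy]-2,2,5a-trimethyl-6-{2-[(1R,3aR,5S,8aR)-1,4,4,6-tetramethyl-1-[(triethylsilyl)oxy]-1,2,3,3a,4,5,8,8a-octahydroazulen-5-yl]ethyl}octahydro-1-benzoxepin-7(2H)-one F12.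
- MeLi with CeCl3, as in step 21, returns to 35.

Step 27. The bromonium ion may form on the upper face instead of the lower one, or be captured by a neighbouring oxygen, because the cycloheptene offers little facial bias.
- Fallback: it sets out from 35. Direct oxygen transfer with dimethyldioxirane (or a buffered peroxy acid) reaches the face the electrophile prefers and gives 37 in one step.
- It is the right choice exactly when the bromonium route fails for facial reasons.

## Further compounds

F1 | step 6 | methyl (2Z)-3-iodo-4,8-dimethyl-4-[(triethylsilyl)oxy]nona-2,7-dienoate (4R) | COC(=O)/C=C(\I)[C@](C)(O[Si](CC)(CC)CC)CCC=C(C)C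
F2 | step 6 | methyl (2E)-[(2R,5S)-2-methyl-5-(prop-1-en-2-yl)-2-[(triethylsilyl)oxy]cyclopentylidene]acetate | COC(=O)/C=C1\[C@H](C(C)=C)CC[C@@]1(C)O[Si](CC)(CC)CC
F3 | step 10 | 5-[(1R,2R,5R)-2-methyl-5-(prop-1-en-2-yl)-2-[(triethylsilyl)oxy]cyclopentyl]pent-1-en-3-ol (carbinol epimers) | CC(=C)[C@@H]1CC[C@@](C)(O[Si](CC)(CC)CC)[C@@H]1CCC(O)C=C
F4 | step 10 | (1R,3aR,8aR)-1,4-dimethyl-1-[(triethylsilyl)oxy]-1,2,3,3a,6,7,8,8a-octahydroazulen-6-ol (carbinol epimers) | OC1C=C(C)[C@@H]2CC[C@@](C)(O[Si](CC)(CC)CC)[C@@H]2CC1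
F5 | step 19 | (3R,4R)-4-hydroxy-3-[(3R)-3-hydroxy-4-methylpent-4-en-1-yl]-3-methyl-2-methylidenecyclohexan-1-one | O[C@@H]1CCC(=O)C(=C)[C@@]1(C)CC[C@@H](O)C(C)=C
F6 | step 19 | {[(3R,5aR,9aR)-3-hydroxy-2,5a-dimethyl-6-methylidene-7-oxodecahydro-1-benzoxepin-2-yl]methyl}mercury chloride (C2′ epimers) | CC1(C[Hg]Cl)O[C@@H]2CCC(=O)C(=C)[C@@]2(C)CC[C@H]1O
F7 | step 24 | methyl 2-[(1R,3aR,5R,8aR)-1,4,4-trimethyl-6-oxo-1-[(triethylsilyl)oxy]decahydroazulen-5-yl]acetate | COC(=O)C[C@@H]1C(C)(C)[C@@H]2CC[C@@](C)(O[Si](CC)(CC)CC)[C@@H]2CCC1=O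
F8 | step 24 | methyl 2-[(1R,3aR,5R,8aR)-1,4,4-trimethyl-1-[(triethylsilyl)oxy]-6-{[(trifluoromethyl)sulfonyl]oxy}-1,2,3,3a,4,5,8,8a-octahydroazulen-5-yl]acetate | COC(=O)C[C@@H]1C(C)(C)[C@@H]2CC[C@@](C)(O[Si](CC)(CC)CC)[C@@H]2CC=C1OS(=O)(=O)C(F)(F)F
F9 | step 24 | methyl 2-[(1R,3aR,5S,8aR)-1,4,4,6-tetramethyl-1-[(triethylsilyl)oxy]-1,2,3,3a,4,5,8,8a-octahydroazulen-5-yl]acetate | COC(=O)C[C@@H]1C(C)(C)[C@@H]2CC[C@@](C)(O[Si](CC)(CC)CC)[C@@H]2CC=C1C
F10 | step 24 | 2-[(1R,3aR,5S,8aR)-1,4,4,6-tetramethyl-1-[(triethylsilyl)oxy]-1,2,3,3a,4,5,8,8a-octahydroazulen-5-yl]acetic acid | OC(=O)C[C@@H]1C(C)(C)[C@@H]2CC[C@@](C)(O[Si](CC)(CC)CC)[C@@H]2CC=C1C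
F11 | step 24 | 1,3-dioxoisoindolin-2-yl 2-[(1R,3aR,5S,8aR)-1,4,4,6-tetramethyl-1-[(triethylsilyl)oxy]-1,2,3,3a,4,5,8,8a-octahydroazulen-5-yl]acetate | O=C(C[C@@H]1C(C)(C)[C@@H]2CC[C@@](C)(O[Si](CC)(CC)CC)[C@@H]2CC=C1C)ON1C(=O)c2ccccc2C1=O
F12 | step 24 | (3R,5aR,6R,9aR)-3-[(tert-butyldimethylsilyl)oxy]-2,2,5a-trimethyl-6-{2-[(1R,3aR,5S,8aR)-1,4,4,6-tetramethyl-1-[(triethylsilyl)oxy]-1,2,3,3a,4,5,8,8a-octahydroazulen-5-yl]ethyl}octahydro-1-benzoxepin-7(2H)-one | CC1(C)O[C@@H]2CCC(=O)[C@H](CC[C@@H]3C(C)(C)[C@@H]4CC[C@@](C)(O[Si](CC)(CC)CC)[C@@H]4CC=C3C)[C@@]2(C)CC[C@H]1O[Si](C)(C)C(C)(C)C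
F0 | step 27 | none | none
A1 | alternative 1 | (6S,7R)-6-methyl-7-[(2-methylbut-3-en-2-yl)oxy]-6-(prop-2-en-1-yl)-1,4-dioxaspiro[4.5]decane | C=CC(C)(C)O[C@@H]1CCCC2(OCCO2)[C@@]1(C)CC=C
A2 | alternative 1 | ethylene ketal of trans-fused 2,2,5a-trimethyl-2,5,5a,7,8,9,9a-heptahydro-1-benzoxepin-6-one (product of the key step) | CC1(C)O[C@@H]2CCCC3(OCCO3)[C@@]2(C)CC=C1
A3 | alternative 2 | 3-[6-ethenyl-3-[(tert-butyldimethylsilyl)oxy]-2,2,6-trimethyloxepan-7-yl]propanal oxime | CC1(C)O[C@H](CCC=NO)[C@@](C)(C=C)CC[C@H]1O[Si](C)(C)C(C)(C)C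
A4 | alternative 2 | nitrile oxide from A3 | CC1(C)O[C@H](CCC#[N+][O-])[C@@](C)(C=C)CC[C@H]1O[Si](C)(C)C(C)(C)C
A5 | alternative 2 | isoxazoline-fused perhydrobenzoxepine (product of the key step) | CC1(C)O[C@@H]2CCC3=NOC[C@@H]3[C@@]2(C)CC[C@H]1O[Si](C)(C)C(C)(C)C
A6 | alternative 3 | bis-epoxy allylsilane pivalate: (2Z)-5-{(2R,3R)-3-[2-((2R)-3,3-dimethyloxiran-2-yl)ethyl]-3-methyloxiran-2-yl}-3-[(trimethylsilyl)methyl]pent-2-en-1-yl pivalate | CC(C)(C)C(=O)OC/C=C(\C[Si](C)(C)C)CC[C@H]1O[C@]1(C)CC[C@H]1OC1(C)C
A7 | alternative 3 | [(3R,5aR,6S,9aR)-3-hydroxy-2,2,5a-trimethyl-7-methylidenedecahydro-1-benzoxepin-6-yl]methyl pivalate (product of the key step) | CC1(C)O[C@@H]2CCC(=C)[C@H](COC(=O)C(C)(C)C)[C@@]2(C)CC[C@H]1O
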